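The plan rests on reading C7–C1–C2(O)–C3(O) of the six-membered carbocycle as the carboxyl, ipso, ortho and meta carbons of a benzoate ester, C4–C6 remaining a diene. Numbering: C1 is the ring carbon bearing OH and C7H2OH, C2 the CHOH, C3 and C6 the CH(OBz) carbons, C4=C5 the alkene. Whole-cell toluene dioxygenase turns achiral ethyl benzoate, the precursor, in one operation into the enantiopure cis-2,3-diol diene: both C–O bonds and the C2 configuration are set, no ring is formed. Relay steps then reduce the ester, epoxidise C1=C6 from the O2 face, invert C3 by Mitsunobu benzoylation and open the epoxide at C6 with benzoic acid.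

Key step: step 1

Remark: the C3 inversion is run on the vinyl epoxide and not on the cyclohexadiene, because an activated dienylic hydroxyl would ionise and aromatise to a phenol; "O2 face" means the ring face that carries the C2 hydroxyl.

Step 1
Reactants: 1 ethyl benzoate
Product: 2 ethyl (5S,6R)-5,6-dihydroxycyclohexa-1,3-diene-1-carboxylate
Conditions: E. coli JM109(pDTG601A) whole cells (toluene dioxygenase, IPTG-induced), glucose, air, pH 7 mineral medium, 35 °C; EtOAc extraction
Reagents that add atoms: dioxygen, O=O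
Why: Rieske non-haem iron dioxygenation: the mononuclear iron site, supplied with two electrons from NADH through the ferredoxin chain, binds O2 and transfers both oxygen atoms to the same face of the arene, so the C2–O and C3–O bonds (ortho and meta to the ester) form suprafacially and the aromatic ring becomes a cis-diol diene. The closest known reaction type is the toluene dioxygenase cis-dihydroxylation of monosubstituted benzenes such as halobenzenes and benzoate esters. No ring is closed. Both new stereocentres (C2 = 6R and C3 = 5S of the product) are fixed by the chiral active site, which holds the substituent in one orientation and presents a single enantioface of the ortho,meta bond to the iron-bound oxygen. The step needs ortho,meta regioselectivity over ipso,ortho or meta,para attack and a single enantioface; the fit of the CO2Et group in the substrate pocket secures both, and the absence of the cis-diol dehydrogenase in the recombinant strain prevents re-aromatisation to the catechol.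

Step 2
Reactants: 2 ethyl (5S,6R)-5,6-dihydroxycyclohexa-1,3-diene-1-carboxylate
Product: 3 ethyl (5S,6R)-5-[(tert-butyldimethylsilyl)oxy]-6-hydroxycyclohexa-1,3-diene-1-carboxylate
Conditions: TBSCl (1.05 equiv), imidazole, DMF, −20 → 0 °C
Reagents that add atoms: tert-butyldimethylsilyl chloride, CC(C)(C)[Si](C)(C)Cl
Why: Regioselective silyl ether formation: O3–H, flanked by an unsubstituted vinyl CH, is less hindered than O2–H, which sits beside the ester-bearing C1 and is hydrogen-bonded to the carbonyl, so one equivalent of TBSCl should cap O3 without touching a stereocentre.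

Step 3
Reactants: 3 ethyl (5S,6R)-5-[(tert-butyldimethylsilyl)oxy]-6-hydroxycyclohexa-1,3-diene-1-carboxylate
Product: 4 (1R,6S)-6-[(tert-butyldimethylsilyl)oxy]-2-(hydroxymethyl)cyclohexa-2,4-dien-1-ol
Conditions: DIBAL-H (3.5 equiv), CH2Cl2, −78 °C; Rochelle salt work-up
Reagents that add atoms: none
Why: DIBAL-H reduction of an α,β-unsaturated ester proceeds by 1,2-hydride delivery through the aldehyde to the allylic alcohol C7–OH and leaves the diene, the silyl ether and both stereocentres untouched (one equivalent is consumed by O2–H).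

Step 4
Reactants: 4 (1R,6S)-6-[(tert-butyldimethylsilyl)oxy]-2-(hydroxymethyl)cyclohexa-2,4-dien-1-ol
Product: 5 (1R,6S)-6-[(tert-butyldimethylsilyl)oxy]-2-[(trityloxy)methyl]cyclohexa-2,4-dien-1-ol
Conditions: TrCl, Et3N, DMAP (cat.), CH2Cl2, 0 °C → rt
Reagents that add atoms: trityl chloride, ClC(c1ccccc1)(c1ccccc1)c1ccccc1
Why: Tritylation (SN1 transfer of the trityl cation under base) is selective for the primary allylic C7–OH over the hindered secondary O2–H and keeps the acid-labile dienol under basic conditions.

Step 5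
Reactants: 5 (1R,6S)-6-[(tert-butyldimethylsilyl)oxy]-2-[(trityloxy)methyl]cyclohexa-2,4-dien-1-ol
Product: 6 (1S,2S,3S,6R)-3-[(tert-butyldimethylsilyl)oxy]-1-[(trityloxy)methyl]-7-oxabicyclo[4.1.0]hept-4-en-2-ol
Conditions: VO(acac)2 (5 mol %), t-BuOOH (1.2 equiv, in decane), CH2Cl2, 0 °C
Reagents that add atoms: tert-butyl hydroperoxide, CC(C)(C)OO
Why: Hydroxyl-directed vanadium-catalysed epoxidation of an allylic alcohol: the vanadate ester of O2–H delivers the peroxide oxygen to the adjacent trisubstituted C1=C6 bond on the O2 face (syn), setting C1 (S) and C6 (R), while C4=C5, which has no free allylic hydroxyl, should be left alone.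

Step 6
Reactants: 6 (1S,2S,3S,6R)-3-[(tert-butyldimethylsilyl)oxy]-1-[(trityloxy)methyl]-7-oxabicyclo[4.1.0]hept-4-en-2-ol
Product: 7 (1S,2S,3S,6R)-1-[(trityloxy)methyl]-7-oxabicyclo[4.1.0]hept-4-ene-2,3-diol
Conditions: TBAF (1.1 equiv), THF, 0 °C
Reagents that add atoms: none
Why: Fluoride-induced desilylation frees O3–H under non-acidic conditions that the vinyl epoxide and the trityl ether tolerate, and the syn epoxy alcohol cannot undergo Payne migration, so no stereocentre changes.

Step 7
Reactants: 7 (1S,2S,3S,6R)-1-[(trityloxy)methyl]-7-oxabicyclo[4.1.0]hept-4-ene-2,3-diol, 8 benzoic acid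
Product: 9 (1S,2S,3R,6R)-2-hydroxy-1-[(trityloxy)methyl]-7-oxabicyclo[4.1.0]hept-4-en-3-yl benzoate
Conditions: PPh3 (1.3 equiv), DIAD (1.3 equiv), THF, 0 °C → rt
Reagents that add atoms: benzoic acid (8), O=C(O)c1ccccc1
Why: Mitsunobu esterification: of the two hydroxyls of the cis-diol only the allylic O3–H should be displaced (C2 is neopentyl-like beside the fully substituted epoxide carbon), so benzoate attacks C3 of the oxyphosphonium salt by SN2 and inverts it from 3S to 3R, placing O3 trans to O2.

Step 8
Reactants: 9 (1S,2S,3R,6R)-2-hydroxy-1-[(trityloxy)methyl]-7-oxabicyclo[4.1.0]hept-4-en-3-yl benzoate, 8 benzoic acid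
Product: 10 (1S,2S,3R,6S)-1,2-dihydroxy-1-[(trityloxy)methyl]cyclohex-4-ene-3,6-diyl dibenzoate
Conditions: Ti(OiPr)4 (1.5 equiv), PhCO2H (1.5 equiv), CH2Cl2, rt; aq. tartaric acid work-up
Reagents that add atoms: benzoic acid (8), O=C(O)c1ccccc1
Why: Titanium tetraisopropoxide-mediated C3-selective opening of a 2,3-epoxy alcohol by a carboxylic acid: titanium bridges O2 and the syn epoxide oxygen and benzoate attacks the allylic secondary C6, not the fully substituted C1, from the face opposite the C6–O bond, so C6 is inverted (O6 trans to O1) and C1 keeps its oxygen on the O2 face.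

Step 9
Reactants: 10 (1S,2S,3R,6S)-1,2-dihydroxy-1-[(trityloxy)methyl]cyclohex-4-ene-3,6-diyl dibenzoate
Product: 11 (1S,2S,3R,6S)-1,2-dihydroxy-1-(hydroxymethyl)cyclohex-4-ene-3,6-diyl dibenzoate
Conditions: TsOH·H2O (cat.), MeOH–CH2Cl2, 0 °C → rt
Reagents that add atoms: none
Why: Acid-catalysed solvolysis of the trityl ether (SN1, trityl cation trapped by methanol) releases C7–OH under conditions too mild to transesterify or shift the two benzoates, and no stereocentre is involved.

Compound list

1 | ethyl benzoate | CCOC(=O)c1ccccc1 | starting material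
2 | ethyl (5S,6R)-5,6-dihydroxycyclohexa-1,3-diene-1-carboxylate | CCOC(=O)C1=CC=C[C@H](O)[C@@H]1O | intermediate
3 | ethyl (5S,6R)-5-[(tert-butyldimethylsilyl)oxy]-6-hydroxycyclohexa-1,3-diene-1-carboxylate | CCOC(=O)C1=CC=C[C@H](O[Si](C)(C)C(C)(C)C)[C@@H]1O | intermediate
4 | (1R,6S)-6-[(tert-butyldimethylsilyl)oxy]-2-(hydroxymethyl)cyclohexa-2,4-dien-1-ol | OCC1=CC=C[C@H](O[Si](C)(C)C(C)(C)C)[C@@H]1O | intermediate
5 | (1R,6S)-6-[(tert-butyldimethylsilyl)oxy]-2-[(trityloxy)methyl]cyclohexa-2,4-dien-1-ol | C(OCC1=CC=C[C@H](O[Si](C)(C)C(C)(C)C)[C@@H]1O)(c2ccccc2)(c3ccccc3)c4ccccc4 | intermediate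
6 | (1S,2S,3S,6R)-3-[(tert-butyldimethylsilyl)oxy]-1-[(trityloxy)methyl]-7-oxabicyclo[4.1.0]hept-4-en-2-ol | C(OC[C@@]12O[C@@H]1C=C[C@H](O[Si](C)(C)C(C)(C)C)[C@@H]2O)(c3ccccc3)(c4ccccc4)c5ccccc5 | intermediate
7 | (1S,2S,3S,6R)-1-[(trityloxy)methyl]-7-oxabicyclo[4.1.0]hept-4-ene-2,3-diol | C(OC[C@@]12O[C@@H]1C=C[C@H](O)[C@@H]2O)(c3ccccc3)(c4ccccc4)c5ccccc5 | intermediate
8 | benzoic acid | O=C(O)c1ccccc1 | starting material
9 | (1S,2S,3R,6R)-2-hydroxy-1-[(trityloxy)methyl]-7-oxabicyclo[4.1.0]hept-4-en-3-yl benzoate | C(OC[C@@]12O[C@@H]1C=C[C@@H](OC(=O)c6ccccc6)[C@@H]2O)(c3ccccc3)(c4ccccc4)c5ccccc5 | intermediate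
10 | (1S,2S,3R,6S)-1,2-dihydroxy-1-[(trityloxy)methyl]cyclohex-4-ene-3,6-diyl dibenzoate | C(OC[C@]1(O)[C@@H](O)[C@H](OC(=O)c2ccccc2)C=C[C@@H]1OC(=O)c3ccccc3)(c4ccccc4)(c5ccccc5)c6ccccc6 | intermediate
11 | (1S,2S,3R,6S)-1,2-dihydroxy-1-(hydroxymethyl)cyclohex-4-ene-3,6-diyl dibenzoate (CNP0212417.1) | OC[C@]1(O)[C@@H](O)[C@H](OC(=O)c2ccccc2)C=C[C@@H]1OC(=O)c3ccccc3 | target

Total step count: 9. Longest linear sequence: 9 steps (1 → 11; benzoic acid 8 enters in steps 7 and 8).

Steps most likely to fail

Step 7 (Mitsunobu inversion at C3). Activation may spread to O2–H, or the phosphine/benzoate pair may attack the vinyl epoxide (directly or in the SN2′ sense) faster than benzoate displaces the C3 oxyphosphonium group. The fallback sets out from 6 and comes back at 11; it reverses the order so that the inversion is run on a molecule with one free hydroxyl and no epoxide. Compound 6 is opened with Ti(OiPr)4/PhCO2H, as in step 8, to the 6-benzoate diol silyl ether F1. Its cis O1/O2 diol is closed with 2-methoxypropene and PPTS to the acetonide F2. HF·pyridine removes the silyl group to give the allylic alcohol F3. Mitsunobu benzoylation (PhCO2H, PPh3, DIAD) then gives the inverted dibenzoate acetonide F4, and aqueous TFA in CH2Cl2 at 0 °C cleaves acetonide and trityl ether together to give 11.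

Step 5 (directed epoxidation). The electron-rich dienol may be oxidised at the carbinol carbon and then aromatise, or dimerise faster than oxygen is transferred, or oxygen may be delivered partly to the wrong face. The fallback sets out from 4 and comes back at 6; it epoxidises before tritylation, under reagent control. Sharpless asymmetric epoxidation of the primary allylic alcohol of 4 (Ti(OiPr)4, D-(−)-diethyl tartrate, t-BuOOH, 4 Å MS, CH2Cl2, −20 °C) uses the tartrate enantiomer whose face rule points to the O2 face, so reagent and substrate bias agree, and should give the epoxy diol F5. Tritylation of its primary hydroxyl (TrCl, Et3N, DMAP) gives 6.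

Step 2 (regioselective silylation). The silyl chloride may not discriminate enough between the two secondary allylic hydroxyls, giving O2 silylation, bis-silylation or silyl migration. The fallback sets out from 2 and comes back at 5; it builds the steric bias first. Unprotected 2 is reduced with excess DIBAL-H (non-aqueous sulfate work-up) to the triol F6, and the primary hydroxyl is tritylated to the trityl ether diol F7. The trityloxymethyl group on C1 then shields O2–H, so TBSCl/imidazole should cap O3 only and give 5.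

Further compounds

F1 | step 7 | (1S,4S,5S,6S)-4-[(tert-butyldimethylsilyl)oxy]-5,6-dihydroxy-6-[(trityloxy)methyl]cyclohex-2-en-1-yl benzoate | C(OC[C@]1(O)[C@@H](O)[C@@H](O[Si](C)(C)C(C)(C)C)C=C[C@@H]1OC(=O)c2ccccc2)(c3ccccc3)(c4ccccc4)c5ccccc5
F2 | step 7 | O1,O2-isopropylidene acetal (acetonide) of F1 | C(OC[C@]12OC(C)(C)O[C@H]1[C@@H](O[Si](C)(C)C(C)(C)C)C=C[C@@H]2OC(=O)c3ccccc3)(c4ccccc4)(c5ccccc5)c6ccccc6
F3 | step 7 | 3-hydroxy acetonide (F2 without the silyl group; O3 cis to the acetonide) | C(OC[C@]12OC(C)(C)O[C@H]1[C@@H](O)C=C[C@@H]2OC(=O)c3ccccc3)(c4ccccc4)(c5ccccc5)c6ccccc6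
F4 | step 7 | 1,2-O-isopropylidene-7-O-trityl derivative of 11 (3,6-dibenzoate, C3 inverted) | C(OC[C@]12OC(C)(C)O[C@H]1[C@H](OC(=O)c7ccccc7)C=C[C@@H]2OC(=O)c3ccccc3)(c4ccccc4)(c5ccccc5)c6ccccc6
F5 | step 5 | (1S,2S,3S,6R)-3-[(tert-butyldimethylsilyl)oxy]-1-(hydroxymethyl)-7-oxabicyclo[4.1.0]hept-4-en-2-ol | OC[C@@]12O[C@@H]1C=C[C@H](O[Si](C)(C)C(C)(C)C)[C@@H]2O
F6 | step 2 | (1S,2R)-3-(hydroxymethyl)cyclohexa-3,5-diene-1,2-diol | OCC1=CC=C[C@H](O)[C@@H]1O
F7 | step 2 | (1S,2R)-3-[(trityloxy)methyl]cyclohexa-3,5-diene-1,2-diol | C(OCC1=CC=C[C@H](O)[C@@H]1O)(c2ccccc2)(c3ccccc3)c4ccccc4
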